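The starting material has two ways out: with the coupling partner it gives the target, and with the second substrate it gives the cross product. Both steps are first order in [starting material], so it cancels from their ratio, and the target's share of new product follows [coupling partner]/[second substrate].

| flask | starting material | second substrate | solid reagent | temperature | time | remark |
|---|---|---|---|---|---|---|
| Saturday's | 0.25 M | 1.00 equiv (in portions, 3, over 4.0 d) | 2.00 equiv | 0 °C | 5.0 d | first portion at the start, last at 4.0 d |
| Thursday's | 0.25 M (fed, over 4.0 d) | 1.00 equiv | 2.00 equiv | 0 °C | 5.0 d | all else is in the flask from the start; the feed brings no volume worth counting |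
| Sunday's | 0.25 M (fed, over 4.0 d) | 1.00 equiv | 2.00 equiv |  | 5.0 d | the addition at −40 °C, then warmed to 0 °C; the feed brings no volume worth counting |
| Friday's | 0.25 M | 1.00 equiv | 2.00 equiv | 0 °C | 5.0 d | everything together at the start |

* the flask with the highest share of target in target plus cross product ("all alike" if they lie within 1.5 percentage points) (Saturday's / Thursday's / Sunday's / Friday's / all alike)
* share of target in target plus cross product at the end, Saturday's
* share of target in target plus cross product at the end, Thursday's
* share of target in target plus cross product at the end, Sunday's
* share of target in target plus cross product at the end, Friday's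

- solid, in amounts per volume of the solution: solid reagent
- all constants are for 0 °C and move with temperature by the activation energies and enthalpies
- at the start none of the solid reagent is in solution

    second substrate + coupling partner → second product (k1 = 0.280 L mol⁻¹ h⁻¹, Ea1 = 69.0 kJ mol⁻¹)
    starting material + coupling partner → target (k2 = 0.0917 L mol⁻¹ h⁻¹, Ea2 = 79.0 kJ mol⁻¹)
    starting material + second substrate → cross product (k3 = 0.105 L mol⁻¹ h⁻¹, Ea3 = 61.0 kJ mol⁻¹)
    solid reagent ⇌ coupling partner, rate k4*(cs4 - [coupling partner]) while solid is left; crystals form when [coupling partner] > cs4 (cs4 = 0.13 M, k4 = 0.0197 h⁻¹)
    target ⇌ isomer of the product (K5 = 0.34, k5 = 0.0632 h⁻¹, Ea5 = 84.0 kJ mol⁻¹, ΔH5 = −36.0 kJ mol⁻¹)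
    (constants at 0 °C)

We turn the question round and ask what target forming faster than cross product would require. The two form equally fast when [coupling partner]/[second substrate] equals the cross step's constant over the target step's, 1.15. This is the critical ratio, a selectivity factor. The coupling partner comes from a solid and stands at 0.13 M at saturation, so even then [second substrate] would have to lie below

cs4 / critical ratio = 0.114 M

Friday's full charge of 0.250 M stands 2.19 times above that line, while Saturday's first portion of 0.0833 M lies below it.

Early on Friday's, though, the partner's first-order loss is faster than its dissolving coefficient, so we estimate it at a resting level where dissolving equals consumption: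

[coupling partner] = k4·cs4 / (k4 + k1[second substrate] + k2[starting material])

With share = ratio / (ratio + critical ratio), the openings are:

Friday's: [coupling partner] = 0.0227 M, ratio 0.0910, share 7.36%

Saturday's: [coupling partner] = 0.0388 M, ratio 0.466, share 28.9%

Our reckoning therefore puts Saturday's opening above Friday's. It gives openings and no end figures, and we expect Friday's share to climb from its opening as second substrate is spent.

The forecast names Saturday's and gives 35%, 31%, 20% and 24% for Saturday's, Thursday's, Sunday's and Friday's, holding that “portionwise addition of the second substrate suppresses that cross reaction best”.

The simulation puts Saturday's highest, with 32.3%, then Thursday's 22.8%, Sunday's 20.9% and Friday's 17.9%.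

On Saturday's at 5.00 d, with 0.0538 M of coupling partner against 0.0611 M of second substrate, the ratio reads 0.880, under the critical 1.15, so the cross step is still running faster than the target step. The neighbour charged with 0.250 equiv of second substrate reads 5.88 at that time, above the critical ratio, and its share of target ends at 71.3%.

Its constants were set for the occasion, and the outcome is calculated.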